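## The problem

Target 27 consists of three arenes. Ring A is fused to a 2,3-dihydro-1,4-dioxine (O1, C2, C3, O4, C4a to C8a). C2 carries a 4-hydroxy-3,5-dimethoxyphenyl (syringyl) group, C3 a hydroxymethyl group and C5 a free phenol, and C7 is joined through an E-alkene to a resorcinol ring. Ring A is 1,2,3-trioxygenated, but only O4 (on C4a) and O1 (on C8a) belong to the heterocycle, so any synthesis must decide which of two nearly equal oxygens binds the benzylic carbon C2 and which binds C3; the wrong choice gives a constitutional isomer. The two stereocentres C2 and C3 are both S, with their substituents trans. C2 is benzylic to a para-oxygenated ring and can in principle be equilibrated through a quinone methide towards the more stable trans isomer, whereas C3 cannot be repaired; C3 can therefore steer C2 but not the reverse, and the absolute configuration must be secured at C3. The stilbene alkene forbids late hydrogenolysis and dislikes strong protic acid, the C2–O1 bond ionises under Lewis acids, the five phenols are sensitive to air and base and must be released last, and the two methyl ethers must survive that release. The feature to exploit is that O4 and O1 sit on adjacent carbons beside the C5 oxygen, which is the pattern left when a 3-alkoxybenzyne (triple bond C4a–C8a) takes up a nucleophile at the remote carbon and an electrophile at the near one. If both partners are oxygen atoms of one C2–C3 chain, the dioxane closes without any bond to a stereocentre being touched.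

## Retrosynthesis

**27 ⇒ 26.** Only five O–benzyl bonds are cut.
- Phenol silyl ethers would not survive the fluoride of the ring-forming step.
- Acetal-type phenol protection could not be told apart from the aldehyde acetal carried at C7.
- Hydrogenolysis is excluded once the alkene exists.
- The skeleton stays the same, but 26 has no acidic proton.
- The forward reaction must cleave four aryl and one alkyl benzyl ether while sparing the alkene, two methyl ethers and the C2–O1 bond.

**26 ⇒ 25 + 20.** The alkene is cut.
- The neighbouring cut, aryl–vinyl at C7, would need a second halogen on ring A, which could not be distinguished in the bromine–lithium exchange that makes the aryne precursor.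
- The olefination cut removes the whole resorcinol third of the molecule and leaves aldehyde 25.
- The forward reaction must be E-selective and must not deprotonate C2 or C3.

**25 ⇒ 24.** The carbonyl is masked as a dioxolane. A free aldehyde would be attacked by every reactive species of the annulation (alkoxide, aryl anion, aryne). An ester would cost two redox steps afterwards, whereas the acetal costs one mild hydrolysis.

**24 ⇒ 11 + 18, through aryne 22.** Both aryl–oxygen bonds, O1–C8a and O4–C4a, are cut.
- The neighbouring alkyl–oxygen cuts (O1–C2, O4–C3) each endanger a stereocentre. They also need a pyrogallol whose two ring oxygens are differentiated by protecting groups.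
- Cutting a single aryl–oxygen bond needs a halogen and a second, separate ring-forming event.
- The double cut removes the ring and the regiochemical problem together. Compound 24 falls into an achiral arene half and an acyclic chain with one nucleophilic and one electrophilic oxygen.
- Three things are asked of the forward step.
  - The C2 oxygen must enter at C8a.
  - The C3 oxygen must be electrophilic, hence the inner atom of a tert-butyl peroxide.
  - The aryl anion 23 must meet no proton.
- The free alcohol 10 fails the third demand, because its own O–H would quench 23 the moment it forms. It is therefore used as silyl ether 11. Fluoride turns 11 into alkoxide 21 without leaving a proton source, so the same reagent unmasks both partners.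
- An ether solvent replaces the usual C–H-acidic nitrile. An excess of 18 serves to consume the tert-butoxy anion that is released.

**11 ⇒ 10 ⇒ 9 ⇒ 6 + 7.** The C3–O4 bond is cut.
- No method converts an alcohol into a tert-butyl peroxide with retention.
- Opening an aryl epoxide with 7 would place the peroxide on the benzylic carbon, which is the wrong atom.
- Displacement of a sulfonate by the anion of 7 remains. It inverts, so the syn array of 10 requires the anti alcohol 6.
- The C2 oxygen must meanwhile carry a group that cannot participate (no ester) and that leaves without reductant or strong base. This points to a p-methoxybenzyl ether.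

**6 ⇒ 5 ⇒ 4 ⇒ 3.** The benzylic C–O bond is cut back to an epoxide.
- An asymmetric dihydroxylation would give the syn diol with two undifferentiated hydroxyls, which is the wrong relative configuration for an inverting displacement.
- Benzylic opening of trans-epoxide 5 gives the anti array and differentiates the two oxygens in one step.
- The epoxide comes from allylic alcohol 3 by reagent-controlled epoxidation, the single source of absolute configuration.
- The forward opening must proceed with clean inversion.

**3 ⇒ 2 ⇒ 1.** Functional-group changes lead to commercial sinapic acid 1, which already holds the E-alkene and the full oxygenation of the syringyl ring.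

**18 ⇒ 15 ⇒ 14 ⇒ 13 ⇒ 12.** The C–Si and O–S bonds are cut back to ortho-bromophenol 15.
- In 14 the phenol oxygen sits on the future C4a, bromine on C8a, the benzyl ether on C5 and the aldehyde on C7, so all four positions of ring A are fixed by simple directing effects.
- The only selectivity demanded is mono-benzylation of 12 at the oxygen meta to the aldehyde.

**20 ⇒ 19.** The C–P bond is cut to a commercial benzylic bromide.

## Roads not taken

Alternative 1: Ring A is removed altogether.
- **Cut.** In benzodioxane A1 the bonds C4a–C8a, C7–C8 and C5–C6 are cut. This leads to bis(ynol ether) A2 (ethynyl on O1, silylethynyl on O4) and methyl propiolate A3.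
- **Forward step.** It is a [2+2+2] cycloaddition with [Rh(cod)2]BF4 and BINAP (monovalent rhodium).
- **Merits.**
  - Arene and dioxane arise in one operation, and the C–O bonds at C2 and C3 are never touched.
  - The stereocentres of A2 would come directly from a syn dihydroxylation, with no inversion and no peroxide. In the supply of stereochemistry this road is shorter and safer than steps 1 to 8.
- **Weak points.**
  - Two different ynol ethers must be placed on neighbouring secondary oxygens, so the hydroxyls must be differentiated all the same, under strongly basic elimination conditions.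
  - Secondary and especially benzylic ynol ethers lose alkene by retro-ene reaction on mild warming.
  - The orientation of A3 (ester at C7, not C6) rests on silyl bulk alone.
  - After the key step, silicon at C5 must be oxidised to a phenol and protected, and the ester must be adjusted to the aldehyde.
- **Comparison.** The chosen plan needs one acetal hydrolysis after ring formation, where this road needs about four operations. The chosen precursors 11 and 18 are also storable.

Alternative 2: The O1–C2 bond is cut.
- **Cut.** Benzodioxane A4 is traced to benzodioxole carbinol A5, whose ketal carbon is the future C3.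
- **Forward step.** Triflation of the (R)-carbinol in the presence of a hindered pyridine triggers a 1,2-shift of one ketal oxygen to C2 with inversion. A trialkylsilane then reduces the C3 oxocarbenium ion.
- **Merits.**
  - Only one stereocentre has to be bought, and neither peroxide nor aryne is handled.
  - Ring A arrives as a cheap gallate. The step count is probably lower than in the chosen plan, which must be conceded.
- **Weak points.**
  - Either ketal oxygen can migrate, and this choice fixes the position of C2 relative to C5.
  - The better donor (meta to the ester) must migrate. That leaves the poorer donor (para to the ester, ortho to a mesylate) to stabilise the cation, so migration and cation stabilisation pull in opposite directions.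
  - A syringyl-type benzylic triflate may ionise even with a mesylate on the ring, and inversion would then be lost.
  - C3 is set only by the direction of hydride approach.
  - The mesylates must finally be removed with strong nucleophile or base from an air-sensitive polyphenol.
- **Comparison.** The chosen plan sets regiochemistry through a well-understood aryne distortion. Both stereocentres are fixed before the ring is made.

Alternative 3: O4 is inserted into a C3–C4a bond.
- **Cut.** Benzodioxane A6 is traced to the tertiary hydroperoxide A7 of a 2-aryl-2,3-dihydrobenzofuran.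
- **Forward step.** A boron Lewis acid induces a Hock shift of ring A from C3 to oxygen, and a trialkylsilane reduces the ring-expanded oxocarbenium ion.
- **Merits.**
  - Aryl migration to electron-poor oxygen is among the most dependable peroxide reactions.
  - O1 already sits on C8a and the migrating carbon is C4a, so regiochemistry is built in. In this respect the road is better secured than the chosen plan.
- **Weak points.**
  - The migrating carbon is para to an ester, which lowers its migratory aptitude, while C2 (oxygenated and benzylic) is a strong competitor.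
  - A7 has to be made through a C3 cation that can lose the C2 hydrogen and aromatise to a benzofuran, destroying the only stereocentre present.
  - The silane can reduce the hydroperoxide.
  - The Lewis acid threatens the silyl ether and the C2–O1 bond.
  - C3 again depends on the direction of hydride approach.
- **Comparison.** Both plans use a peroxide oxygen as the electrophile for C4a. The chosen plan does so under anionic conditions, generates no cation beside the syringyl carbon, and creates no stereocentre in the risky step.

Key step: step 14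

Remark on the chemistry: the target string is read as the (2S,3S)-trans isomer. The locants O1, C2 (aryl), C3 (CH2O), O4, C4a to C8a are kept for all benzodioxanes, also where systematic naming would renumber.

## Route

Step 1
Reactants: 1 sinapic acid
Product: 2 benzyl (E)-3-[4-(benzyloxy)-3,5-dimethoxyphenyl]prop-2-enoate
Conditions: BnBr (2.5 equiv), K2CO3, DMF, 60 °C
Reagents that add atoms: benzyl bromide, BrCc1ccccc1
Why: Double Williamson-type O-alkylation; carbonate deprotonates the acid and the hindered phenol and both are capped in one operation, while the E-alkene is untouched.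

Step 2
Reactants: 2 benzyl (E)-3-[4-(benzyloxy)-3,5-dimethoxyphenyl]prop-2-enoate
Product: 3 (E)-3-[4-(benzyloxy)-3,5-dimethoxyphenyl]prop-2-en-1-ol
Conditions: DIBAL-H (2.5 equiv), CH2Cl2, −78 °C; Rochelle salt
Reagents that add atoms: none
Why: 1,2-Reduction of an unsaturated ester with DIBAL-H gives the allylic alcohol without touching the alkene or the aryl benzyl ether; the ester benzyl group leaves as its alcohol.

Step 3
Reactants: 3 (E)-3-[4-(benzyloxy)-3,5-dimethoxyphenyl]prop-2-en-1-ol
Product: 4 {(2R,3R)-3-[4-(benzyloxy)-3,5-dimethoxyphenyl]oxiran-2-yl}methanol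
Conditions: Ti(OiPr)4 (10 mol %), D-(−)-DIPT (12 mol %), PhCMe2OOH, 4 Å MS, CH2Cl2, −20 °C; NaOH/brine work-up
Reagents that add atoms: cumene hydroperoxide, CC(C)(OO)c1ccccc1
Why: Sharpless asymmetric epoxidation of an E-allylic alcohol; the D-(−)-tartrate ligand selects the alkene face that gives the (2R,3R)-epoxide, as with E-cinnamyl alcohols, and this step is the only source of absolute configuration. The catalytic sieve protocol and a basic work-up protect the acid-sensitive aryl epoxide.

Step 4
Reactants: 4 {(2R,3R)-3-[4-(benzyloxy)-3,5-dimethoxyphenyl]oxiran-2-yl}methanol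
Product: 5 (2R,3R)-2-[(benzyloxy)methyl]-3-[4-(benzyloxy)-3,5-dimethoxyphenyl]oxirane
Conditions: NaH, BnBr, Bu4NI (cat.), THF, 0 °C
Reagents that add atoms: benzyl bromide, BrCc1ccccc1
Why: Williamson etherification of the primary alkoxide in an aprotic medium at low temperature, where Payne migration does not compete. The benzyl group blocks the one oxygen that could rival the C2 oxygen in step 14 and falls with the others in step 17.

Step 5
Reactants: 5 (2R,3R)-2-[(benzyloxy)methyl]-3-[4-(benzyloxy)-3,5-dimethoxyphenyl]oxirane
Product: 6 (1S,2R)-3-(benzyloxy)-1-[4-(benzyloxy)-3,5-dimethoxyphenyl]-1-[(4-methoxybenzyl)oxy]propan-2-ol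
Conditions: 4-MeOC6H4CH2OH (3 equiv), Er(OTf)3 (5 mol %), CH2Cl2, −20 °C
Reagents that add atoms: 4-methoxybenzyl alcohol, COc1ccc(CO)cc1
Why: Lewis-acid-catalysed alcoholysis of an aryl epoxide; attack goes to the benzylic carbon, which bears the developing charge, and is further kept away from the other carbon by the inductive pull of CH2OBn. Backside attack inverts the benzylic centre (R to S) and gives the anti array with the secondary hydroxyl free and the benzylic oxygen already carrying a non-participating group.

Step 6
Reactants: 6 (1S,2R)-3-(benzyloxy)-1-[4-(benzyloxy)-3,5-dimethoxyphenyl]-1-[(4-methoxybenzyl)oxy]propan-2-ol; 7 tert-butyl hydroperoxide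
Product: 9 2-(benzyloxy)-5-{(1S,2S)-3-(benzyloxy)-2-(tert-butylperoxy)-1-[(4-methoxybenzyl)oxy]propyl}-1,3-dimethoxybenzene, via triflate 8 (not isolated)
Conditions: Tf2O, 2,6-lutidine, CH2Cl2, −78 °C; then transfer into 7 (anhydrous, in decane)/KOtBu, THF, 0 °C
Reagents that add atoms: none
Why: Alkylation of a hydroperoxide anion by a secondary triflate, a known route to sec-alkyl tert-butyl peroxides; SN2 inversion turns (2R) into (2S) and so sets C3 of the target. The two β-oxygen substituents retard ionisation of 8 and the ether at C1 cannot participate. Keeping 7 in slight excess over KOtBu leaves only the weakly basic peroxide anion, which limits elimination and Kornblum–DeLaMare cleavage.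

Step 7
Reactants: 9 2-(benzyloxy)-5-{(1S,2S)-3-(benzyloxy)-2-(tert-butylperoxy)-1-[(4-methoxybenzyl)oxy]propyl}-1,3-dimethoxybenzene
Product: 10 (1S,2S)-3-(benzyloxy)-1-[4-(benzyloxy)-3,5-dimethoxyphenyl]-2-(tert-butylperoxy)propan-1-ol
Conditions: DDQ, CH2Cl2/pH 7 buffer, 0 °C
Reagents that add atoms: none
Why: Oxidative cleavage of a p-methoxybenzyl ether; dialkyl peroxides and plain benzyl ethers are inert to the quinone. The 3,4,5-trioxygenated ring, whose central oxygen is twisted out of conjugation, is the poorer donor, so hydride abstraction should occur at the anisyl methylene.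

Step 8
Reactants: 10 (1S,2S)-3-(benzyloxy)-1-[4-(benzyloxy)-3,5-dimethoxyphenyl]-2-(tert-butylperoxy)propan-1-ol
Product: 11 {(1S,2S)-3-(benzyloxy)-1-[4-(benzyloxy)-3,5-dimethoxyphenyl]-2-(tert-butylperoxy)propoxy}trimethylsilane
Conditions: TMSCl, imidazole, CH2Cl2, 0 °C; filtration through Et3N-washed silica
Reagents that add atoms: chlorotrimethylsilane, C[Si](C)(C)Cl
Why: Standard silylation of a secondary alcohol; it replaces the only O–H proton of the key-step substrate by a group that fluoride removes without leaving a proton source.

Step 9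
Reactants: 12 3,4-dihydroxybenzaldehyde
Product: 13 3-(benzyloxy)-4-hydroxybenzaldehyde
Conditions: NaH (2.2 equiv), DMSO, 20 °C; BnBr (1.0 equiv); acidic work-up
Reagents that add atoms: benzyl bromide, BrCc1ccccc1
Why: Regioselective Williamson etherification of a catecholate dianion; the 4-oxide is delocalised into the aldehyde and is the weaker nucleophile, so one equivalent of halide alkylates the 3-oxide.

Step 10
Reactants: 13 3-(benzyloxy)-4-hydroxybenzaldehyde
Product: 14 3-(benzyloxy)-5-bromo-4-hydroxybenzaldehyde
Conditions: Br2, NaOAc, AcOH, 20 °C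
Reagents that add atoms: bromine, BrBr
Why: Electrophilic bromination directed by the free phenol to its only open ortho position, as in the bromination of vanillin; the para position is blocked by the aldehyde.

Step 11
Reactants: 14 3-(benzyloxy)-5-bromo-4-hydroxybenzaldehyde
Product: 15 2-(benzyloxy)-6-bromo-4-(1,3-dioxolan-2-yl)phenol
Conditions: HOCH2CH2OH, p-TsOH (cat.), toluene, reflux, Dean–Stark; Et3N quench
Reagents that add atoms: ethylene glycol, OCCO
Why: Acid-catalysed acetalisation with azeotropic removal of water; it shields the aldehyde from n-BuLi in step 12 and from alkoxide, aryl anion and aryne in step 14.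

Step 12
Reactants: 15 2-(benzyloxy)-6-bromo-4-(1,3-dioxolan-2-yl)phenol
Product: 18 2-(benzyloxy)-4-(1,3-dioxolan-2-yl)-6-(trimethylsilyl)phenyl trifluoromethanesulfonate, via aryl silyl ether 16 (not isolated), via lithium phenoxide 17 (not isolated)
Conditions: HMDS, THF, 65 °C, evaporate; n-BuLi, THF, −78 °C; Tf2O, −78 °C; NaHCO3 quench
Reagents that add atoms: hexamethyldisilazane, C[Si](C)(C)N[Si](C)(C)C; triflic anhydride, O=S(=O)(OS(=O)(=O)C(F)(F)F)C(F)(F)F
Why: The standard three-operation conversion of an ortho-bromophenol into an ortho-silylaryl triflate consists of O-silylation, bromine–lithium exchange with retro-Brook O-to-C silyl shift, and triflation of the phenoxide. The same sequence is used for the parent 3-methoxybenzyne precursor. Exchange at −78 °C is faster than any attack on the acetal or the benzyl ether.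

Step 13
Reactants: 19 3,5-bis(benzyloxy)benzyl bromide
Product: 20 diethyl [3,5-bis(benzyloxy)benzyl]phosphonate
Conditions: P(OEt)3, neat, 130 °C
Reagents that add atoms: triethyl phosphite, CCOP(OCC)OCC
Why: Michaelis–Arbuzov reaction of a benzylic bromide; volatile by-product and excess phosphite are removed by distillation.

Step 14
Reactants: 11 {(1S,2S)-3-(benzyloxy)-1-[4-(benzyloxy)-3,5-dimethoxyphenyl]-2-(tert-butylperoxy)propoxy}trimethylsilane; 18 2-(benzyloxy)-4-(1,3-dioxolan-2-yl)-6-(trimethylsilyl)phenyl trifluoromethanesulfonate
Product: 24 (2S,3S)-5-(benzyloxy)-3-[(benzyloxy)methyl]-2-[4-(benzyloxy)-3,5-dimethoxyphenyl]-7-(1,3-dioxolan-2-yl)-2,3-dihydro-1,4-benzodioxine, via caesium alkoxide 21 (not isolated), via aryne 22 (not isolated), via aryl anion 23 (not isolated)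
Conditions: CsF (6 equiv, flame-dried), 18-crown-6, 4 Å MS, THF, 0 → 23 °C; 18 (2 equiv) added slowly
Reagents that add atoms: none
Why: Proposed new method: fluoride removes the O-silyl group of 11 to give the proton-free alkoxide 21 and in parallel triggers 1,2-elimination of 18 to the 3-benzyloxyaryne 22; 21 adds to the aryne carbon remote from the benzyloxy group (O1–C8a), and the 2,6-dioxygenated aryl anion 23 then displaces the tert-butoxy group from the peroxide oxygen on C3 (O4–C4a). The closest known reaction types are the nucleophile-then-electrophile 1,2-difunctionalisation of arynes and the intramolecular etherification of carbanions by dialkyl peroxides; their union, with a tethered peroxide as the electrophile, is what is new. The one ring formed, the dioxane, closes by a 6-exo-tet substitution at oxygen, in which the O–O bond lies outside the forming ring and can line up with the in-plane lone pair of C4a. No stereocentre is created: neither the C2–O1 nor the C3–O4 bond is broken, so the (1S,2S)-syn array of 11 maps onto the (2S,3S)-trans ring. Regioselectivity is required and is secured by the C5 benzyloxy group, whose inductive pull distorts the aryne so that the nucleophile enters at C8a and charge builds up at C4a. Attack at the inner rather than the outer peroxide oxygen follows from the ring size and from the bulk of the tert-butyl group. Quenching of 23 is held back because 11 brings no O–H and THF replaces acetonitrile. Base-induced peroxide cleavage is held back because no base other than fluoride is added, β-peroxy alkoxides are known to persist as the first products of base-catalysed epoxide opening by 7, and the excess aryne consumes the released tert-butoxide.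

Step 15
Reactants: 24 (2S,3S)-5-(benzyloxy)-3-[(benzyloxy)methyl]-2-[4-(benzyloxy)-3,5-dimethoxyphenyl]-7-(1,3-dioxolan-2-yl)-2,3-dihydro-1,4-benzodioxine
Product: 25 (2S,3S)-5-(benzyloxy)-3-[(benzyloxy)methyl]-2-[4-(benzyloxy)-3,5-dimethoxyphenyl]-2,3-dihydro-1,4-benzodioxine-7-carbaldehyde
Conditions: PPTS, acetone/H2O, 50 °C
Reagents that add atoms: water, O
Why: Mild acid hydrolysis of an aryl dioxolane; benzyl ethers and the benzodioxane ring are stable to pyridinium tosylate, so C2 is not put at risk.

Step 16
Reactants: 25 (2S,3S)-5-(benzyloxy)-3-[(benzyloxy)methyl]-2-[4-(benzyloxy)-3,5-dimethoxyphenyl]-2,3-dihydro-1,4-benzodioxine-7-carbaldehyde; 20 diethyl [3,5-bis(benzyloxy)benzyl]phosphonate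
Product: 26 (2S,3S)-5-(benzyloxy)-3-[(benzyloxy)methyl]-2-[4-(benzyloxy)-3,5-dimethoxyphenyl]-7-{(E)-2-[3,5-bis(benzyloxy)phenyl]ethenyl}-2,3-dihydro-1,4-benzodioxine
Conditions: KOtBu, THF, 0 → 23 °C
Reagents that add atoms: none
Why: Horner–Wadsworth–Emmons olefination of an aromatic aldehyde with a benzylic phosphonate; reversible addition and elimination through the less crowded oxaphosphetane give the E-stilbene. C2–H and C3–H are not acidic enough to be touched.

Step 17
Reactants: 26 (2S,3S)-5-(benzyloxy)-3-[(benzyloxy)methyl]-2-[4-(benzyloxy)-3,5-dimethoxyphenyl]-7-{(E)-2-[3,5-bis(benzyloxy)phenyl]ethenyl}-2,3-dihydro-1,4-benzodioxine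
Product: 27 5-{(E)-2-[(2S,3S)-5-hydroxy-2-(4-hydroxy-3,5-dimethoxyphenyl)-3-(hydroxymethyl)-2,3-dihydro-1,4-benzodioxin-7-yl]ethenyl}benzene-1,3-diol (target)
Conditions: BCl3, C6HMe5 (excess), CH2Cl2, −78 °C; MeOH quench at −78 °C
Reagents that add atoms: none
Why: Lewis-acid debenzylation with pentamethylbenzene as a non-basic cation scavenger cleaves aryl and primary alkyl benzyl ethers at −78 °C, where alkenes and aryl methyl ethers are left alone. The scavenger intercepts benzyl cations before they alkylate the electron-rich rings. Any reversible ionisation at C2 should return to the more stable trans isomer, and C3 is not affected.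

## Compound list

1 | sinapic acid, (E)-3-(4-hydroxy-3,5-dimethoxyphenyl)prop-2-enoic acid | COc1cc(/C=C/C(=O)O)cc(OC)c1O | starting material
2 | benzyl (E)-3-[4-(benzyloxy)-3,5-dimethoxyphenyl]prop-2-enoate | COc1cc(/C=C/C(=O)OCc2ccccc2)cc(OC)c1OCc1ccccc1 | intermediate
3 | (E)-3-[4-(benzyloxy)-3,5-dimethoxyphenyl]prop-2-en-1-ol | COc1cc(/C=C/CO)cc(OC)c1OCc1ccccc1 | intermediate
4 | {(2R,3R)-3-[4-(benzyloxy)-3,5-dimethoxyphenyl]oxiran-2-yl}methanol | COc1cc([C@H]2O[C@@H]2CO)cc(OC)c1OCc1ccccc1 | intermediate
5 | (2R,3R)-2-[(benzyloxy)methyl]-3-[4-(benzyloxy)-3,5-dimethoxyphenyl]oxirane | COc1cc([C@H]2O[C@@H]2COCc2ccccc2)cc(OC)c1OCc1ccccc1 | intermediate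
6 | (1S,2R)-3-(benzyloxy)-1-[4-(benzyloxy)-3,5-dimethoxyphenyl]-1-[(4-methoxybenzyl)oxy]propan-2-ol (anti) | COc1cc([C@H](OCc2ccc(OC)cc2)[C@H](O)COCc2ccccc2)cc(OC)c1OCc1ccccc1 | intermediate
7 | tert-butyl hydroperoxide | CC(C)(C)OO | starting material
8 | (1S,2R)-3-(benzyloxy)-1-[4-(benzyloxy)-3,5-dimethoxyphenyl]-1-[(4-methoxybenzyl)oxy]propan-2-yl trifluoromethanesulfonate | COc1cc([C@H](OCc2ccc(OC)cc2)[C@H](OS(=O)(=O)C(F)(F)F)COCc2ccccc2)cc(OC)c1OCc1ccccc1 | intermediate
9 | 2-(benzyloxy)-5-{(1S,2S)-3-(benzyloxy)-2-(tert-butylperoxy)-1-[(4-methoxybenzyl)oxy]propyl}-1,3-dimethoxybenzene (syn) | COc1cc([C@H](OCc2ccc(OC)cc2)[C@@H](OOC(C)(C)C)COCc2ccccc2)cc(OC)c1OCc1ccccc1 | intermediate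
10 | (1S,2S)-3-(benzyloxy)-1-[4-(benzyloxy)-3,5-dimethoxyphenyl]-2-(tert-butylperoxy)propan-1-ol | COc1cc([C@H](O)[C@@H](OOC(C)(C)C)COCc2ccccc2)cc(OC)c1OCc1ccccc1 | intermediate
11 | {(1S,2S)-3-(benzyloxy)-1-[4-(benzyloxy)-3,5-dimethoxyphenyl]-2-(tert-butylperoxy)propoxy}trimethylsilane | COc1cc([C@H](O[Si](C)(C)C)[C@@H](OOC(C)(C)C)COCc2ccccc2)cc(OC)c1OCc1ccccc1 | intermediate
12 | 3,4-dihydroxybenzaldehyde | O=Cc1ccc(O)c(O)c1 | starting material
13 | 3-(benzyloxy)-4-hydroxybenzaldehyde | O=Cc1ccc(O)c(OCc2ccccc2)c1 | intermediate
14 | 3-(benzyloxy)-5-bromo-4-hydroxybenzaldehyde | O=Cc1cc(Br)c(O)c(OCc2ccccc2)c1 | intermediate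
15 | 2-(benzyloxy)-6-bromo-4-(1,3-dioxolan-2-yl)phenol | Oc1c(Br)cc(C2OCCO2)cc1OCc1ccccc1 | intermediate
16 | [2-(benzyloxy)-6-bromo-4-(1,3-dioxolan-2-yl)phenoxy]trimethylsilane | C[Si](C)(C)Oc1c(Br)cc(C2OCCO2)cc1OCc1ccccc1 | intermediate
17 | lithium 2-(benzyloxy)-4-(1,3-dioxolan-2-yl)-6-(trimethylsilyl)phenoxide | [Li+].[O-]c1c(OCc2ccccc2)cc(C2OCCO2)cc1[Si](C)(C)C | intermediate
18 | 2-(benzyloxy)-4-(1,3-dioxolan-2-yl)-6-(trimethylsilyl)phenyl trifluoromethanesulfonate | C[Si](C)(C)c1cc(C2OCCO2)cc(OCc2ccccc2)c1OS(=O)(=O)C(F)(F)F | intermediate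
19 | 3,5-bis(benzyloxy)benzyl bromide | BrCc1cc(OCc2ccccc2)cc(OCc2ccccc2)c1 | starting material
20 | diethyl [3,5-bis(benzyloxy)benzyl]phosphonate | CCOP(=O)(Cc1cc(OCc2ccccc2)cc(OCc2ccccc2)c1)OCC | intermediate
21 | caesium (1S,2S)-3-(benzyloxy)-1-[4-(benzyloxy)-3,5-dimethoxyphenyl]-2-(tert-butylperoxy)propan-1-olate | COc1cc([C@H]([O-])[C@@H](OOC(C)(C)C)COCc2ccccc2)cc(OC)c1OCc1ccccc1.[Cs+] | intermediate
22 | 3-(benzyloxy)-5-(1,3-dioxolan-2-yl)benzyne (triple bond between the future C4a and C8a) | C1#CC=C(C2OCCO2)C=C1OCc1ccccc1 | intermediate
23 | caesium aryl anion: O1 of the (1S,2S)-peroxy chain bound to C8a, carbanion at C4a between O1-bearing C8a and benzyloxy-bearing C5 | COc1cc([C@H](Oc2cc(C3OCCO3)cc(OCc3ccccc3)[c-]2)[C@@H](OOC(C)(C)C)COCc2ccccc2)cc(OC)c1OCc1ccccc1.[Cs+] | intermediate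
24 | (2S,3S)-5-(benzyloxy)-3-[(benzyloxy)methyl]-2-[4-(benzyloxy)-3,5-dimethoxyphenyl]-7-(1,3-dioxolan-2-yl)-2,3-dihydro-1,4-benzodioxine (trans) | COc1cc([C@@H]2Oc3cc(C4OCCO4)cc(OCc4ccccc4)c3O[C@H]2COCc2ccccc2)cc(OC)c1OCc1ccccc1 | intermediate
25 | (2S,3S)-5-(benzyloxy)-3-[(benzyloxy)methyl]-2-[4-(benzyloxy)-3,5-dimethoxyphenyl]-2,3-dihydro-1,4-benzodioxine-7-carbaldehyde | COc1cc([C@@H]2Oc3cc(C=O)cc(OCc4ccccc4)c3O[C@H]2COCc2ccccc2)cc(OC)c1OCc1ccccc1 | intermediate
26 | (2S,3S)-5-(benzyloxy)-3-[(benzyloxy)methyl]-2-[4-(benzyloxy)-3,5-dimethoxyphenyl]-7-{(E)-2-[3,5-bis(benzyloxy)phenyl]ethenyl}-2,3-dihydro-1,4-benzodioxine | COc1cc([C@@H]2Oc3cc(/C=C/c4cc(OCc5ccccc5)cc(OCc5ccccc5)c4)cc(OCc4ccccc4)c3O[C@H]2COCc2ccccc2)cc(OC)c1OCc1ccccc1 | intermediate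
27 | 5-{(E)-2-[(2S,3S)-5-hydroxy-2-(4-hydroxy-3,5-dimethoxyphenyl)-3-(hydroxymethyl)-2,3-dihydro-1,4-benzodioxin-7-yl]ethenyl}benzene-1,3-diol | COc1cc([C@@H]2Oc3cc(/C=C/c4cc(O)cc(O)c4)cc(O)c3O[C@H]2CO)cc(OC)c1O | target

## Step count and least certain steps

Total: 17 steps. Longest linear sequence: 12 steps (steps 1 to 8 and 14 to 17, from sinapic acid 1). The aryne precursor takes four steps (9 to 12) and the phosphonate one step (13).

**Step 14 (key step).**
- *What may go wrong.*
  - The aryl anion may be quenched by adventitious or solvent protons before it reaches the peroxide, which stops the sequence at simple O-arylation.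
  - The aryl anion may abstract the C3 hydrogen through a six-membered transition state, with O–O cleavage.
  - The alkoxide may fragment across C2–C3, or close to an epoxide with loss of the peroxide anion, before it meets the short-lived aryne.
  - The released tert-butoxide may consume the aryne.
  - All four are competing unimolecular or acid–base processes whose rates relative to the desired 6-exo closure are unknown.
- *Fallback.* It uses known reactions and sets out from alcohol 6 and bromophenol 14, in which oxygen, bromine, benzyl ether and aldehyde already occupy C4a, C8a, C5 and C7. Mitsunobu etherification (DIAD, PPh3, toluene) joins the phenol oxygen to the secondary carbon of 6 with inversion and gives aryl ether F1. DDQ then frees benzylic alcohol F2. Intramolecular Buchwald–Hartwig-type etherification (Pd(OAc)2, a bulky di-tert-butyl(biaryl)phosphine, Cs2CO3, toluene, 80 °C) closes O1–C8a with retention at C2. The route is rejoined at aldehyde 25.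

**Step 6.**
- *What may go wrong.* Displacement at a secondary carbon flanked by two oxygenated carbons is slow. Elimination towards the benzylic hydrogen may therefore take over. Aryl-assisted ionisation of the triflate may also occur, with 1,2-aryl shift or erosion of the inversion.
- *Fallback.* The displacement is moved to a triflate without an aryl neighbour, and the C2–aryl bond is formed afterwards. It sets out from tert-butyl hydroperoxide 7. Commercial (S)-3-(benzyloxy)propane-1,2-diol F3 is silylated at the primary hydroxyl (TBSCl, imidazole) to silyl ether F4. This is activated as secondary triflate F5 and displaced with the potassium salt of 7 to give peroxide F6 with inversion. HF·pyridine frees primary alcohol F7, and Dess–Martin oxidation gives α-peroxy aldehyde F8. The Grignard reagent from aryl bromide F9 (Mg, THF) is added at −78 °C in the presence of MgBr2·OEt2, where chelation between the carbonyl and the α-oxygen should favour the syn adduct. After removal of the anti isomer the route is rejoined at peroxy alcohol 10.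

**Step 5.**
- *What may go wrong.* The benzylic C–O bond of this electron-rich epoxide may ionise before the nucleophile arrives, which lowers the fidelity of inversion. Hydride shift to a carbonyl compound and acid-induced self-condensation of the benzylic alcohol nucleophile are further drains.
- *Fallback.* It sets out from the free epoxy alcohol 4 and uses metal-templated delivery. Ti(OiPr)4, pre-exchanged with excess 4-methoxybenzyl alcohol, binds the epoxy alcohol as a chelate and directs opening at the benzylic carbon with inversion to give diol F10. Formation of the stannylene acetal (Bu2SnO) followed by BnBr and CsF benzylates the primary oxygen selectively. The route is rejoined at alcohol 6.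

**Step 17.**
- *What may go wrong.*
  - Lewis-acid ionisation of C2–O1 may cause ring opening or epimerisation.
  - Protonation or alkylation of the electron-rich stilbene may occur.
  - Chelation-assisted loss of a methyl ether next to the freed syringyl oxygen is possible.
  - The primary benzyl ether may cleave incompletely.
  - Five cleavages in one flask multiply each of these risks.
- *Fallback.* It sets out from 24, before the alkene exists. Hydrogenolysis (H2, Pd/C, EtOAc) gives triol F11, and TBSOTf with 2,6-lutidine gives tris(silyl ether) F12. Aprotic acetal cleavage (TESOTf, 2,6-lutidine, then water) gives aldehyde F13. Horner–Wadsworth–Emmons olefination with silyl-protected phosphonate F14 (LiHMDS, THF) gives pentasilyl stilbene F15, and buffered fluoride (TBAF, AcOH, THF) releases target 27.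

## Further compounds

F1 | step 14 | 3-(benzyloxy)-4-({(1S,2S)-3-(benzyloxy)-1-[4-(benzyloxy)-3,5-dimethoxyphenyl]-1-[(4-methoxybenzyl)oxy]propan-2-yl}oxy)-5-bromobenzaldehyde | COc1cc([C@H](OCc2ccc(OC)cc2)[C@@H](Oc2c(Br)cc(C=O)cc2OCc2ccccc2)COCc2ccccc2)cc(OC)c1OCc1ccccc1
F2 | step 14 | 3-(benzyloxy)-4-({(1S,2S)-3-(benzyloxy)-1-[4-(benzyloxy)-3,5-dimethoxyphenyl]-1-hydroxypropan-2-yl}oxy)-5-bromobenzaldehyde | COc1cc([C@H](O)[C@@H](Oc2c(Br)cc(C=O)cc2OCc2ccccc2)COCc2ccccc2)cc(OC)c1OCc1ccccc1
F3 | step 6 | (S)-3-(benzyloxy)propane-1,2-diol | OC[C@H](O)COCc1ccccc1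
F4 | step 6 | (R)-1-(benzyloxy)-3-[(tert-butyldimethylsilyl)oxy]propan-2-ol | CC(C)(C)[Si](C)(C)OC[C@H](O)COCc1ccccc1
F5 | step 6 | (R)-1-(benzyloxy)-3-[(tert-butyldimethylsilyl)oxy]propan-2-yl trifluoromethanesulfonate | CC(C)(C)[Si](C)(C)OC[C@H](OS(=O)(=O)C(F)(F)F)COCc1ccccc1
F6 | step 6 | [(S)-3-(benzyloxy)-2-(tert-butylperoxy)propoxy](tert-butyl)dimethylsilane | CC(C)(C)[Si](C)(C)OC[C@@H](OOC(C)(C)C)COCc1ccccc1
F7 | step 6 | (R)-3-(benzyloxy)-2-(tert-butylperoxy)propan-1-ol | OC[C@@H](OOC(C)(C)C)COCc1ccccc1
F8 | step 6 | (S)-3-(benzyloxy)-2-(tert-butylperoxy)propanal | O=C[C@@H](OOC(C)(C)C)COCc1ccccc1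
F9 | step 6 | 2-(benzyloxy)-5-bromo-1,3-dimethoxybenzene | COc1cc(Br)cc(OC)c1OCc1ccccc1
F10 | step 5 | (2R,3S)-3-[4-(benzyloxy)-3,5-dimethoxyphenyl]-3-[(4-methoxybenzyl)oxy]propane-1,2-diol | COc1cc([C@H](OCc2ccc(OC)cc2)[C@H](O)CO)cc(OC)c1OCc1ccccc1
F11 | step 17 | (2S,3S)-7-(1,3-dioxolan-2-yl)-2-(4-hydroxy-3,5-dimethoxyphenyl)-3-(hydroxymethyl)-2,3-dihydro-1,4-benzodioxin-5-ol | COc1cc([C@@H]2Oc3cc(C4OCCO4)cc(O)c3O[C@H]2CO)cc(OC)c1O
F12 | step 17 | tris(tert-butyldimethylsilyl) ether of F11 (at C5–O, syringyl O and CH2O) | COc1cc([C@@H]2Oc3cc(C4OCCO4)cc(O[Si](C)(C)C(C)(C)C)c3O[C@H]2CO[Si](C)(C)C(C)(C)C)cc(OC)c1O[Si](C)(C)C(C)(C)C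
F13 | step 17 | (2S,3S)-5-[(tert-butyldimethylsilyl)oxy]-3-{[(tert-butyldimethylsilyl)oxy]methyl}-2-{4-[(tert-butyldimethylsilyl)oxy]-3,5-dimethoxyphenyl}-2,3-dihydro-1,4-benzodioxine-7-carbaldehyde | COc1cc([C@@H]2Oc3cc(C=O)cc(O[Si](C)(C)C(C)(C)C)c3O[C@H]2CO[Si](C)(C)C(C)(C)C)cc(OC)c1O[Si](C)(C)C(C)(C)C
F14 | step 17 | diethyl {3,5-bis[(tert-butyldimethylsilyl)oxy]benzyl}phosphonate | CCOP(=O)(Cc1cc(O[Si](C)(C)C(C)(C)C)cc(O[Si](C)(C)C(C)(C)C)c1)OCC
F15 | step 17 | penta(tert-butyldimethylsilyl) ether of 27, (2S,3S), E-alkene | COc1cc([C@@H]2Oc3cc(/C=C/c4cc(O[Si](C)(C)C(C)(C)C)cc(O[Si](C)(C)C(C)(C)C)c4)cc(O[Si](C)(C)C(C)(C)C)c3O[C@H]2CO[Si](C)(C)C(C)(C)C)cc(OC)c1O[Si](C)(C)C(C)(C)C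
A1 | alternative 1 | methyl (2S,3S)-5-[benzyl(dimethyl)silyl]-3-[(benzyloxy)methyl]-2-[4-(benzyloxy)-3,5-dimethoxyphenyl]-2,3-dihydro-1,4-benzodioxine-7-carboxylate | COc1cc([C@@H]2Oc3cc(C(=O)OC)cc([Si](C)(C)Cc4ccccc4)c3O[C@H]2COCc2ccccc2)cc(OC)c1OCc1ccccc1
A2 | alternative 1 | 2-(benzyloxy)-5-[(1S,2S)-3-(benzyloxy)-2-({[benzyl(dimethyl)silyl]ethynyl}oxy)-1-(ethynyloxy)propyl]-1,3-dimethoxybenzene | COc1cc([C@H](OC#C)[C@@H](OC#C[Si](C)(C)Cc2ccccc2)COCc2ccccc2)cc(OC)c1OCc1ccccc1
A3 | alternative 1 | methyl propiolate | C#CC(=O)OC
A4 | alternative 2 | methyl (2S,3S)-3-[(benzyloxy)methyl]-2-{3,5-dimethoxy-4-[(methylsulfonyl)oxy]phenyl}-5-[(methylsulfonyl)oxy]-2,3-dihydro-1,4-benzodioxine-7-carboxylate | COc1cc([C@@H]2Oc3cc(C(=O)OC)cc(OS(C)(=O)=O)c3O[C@H]2COCc2ccccc2)cc(OC)c1OS(C)(=O)=O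
A5 | alternative 2 | methyl 2-[(benzyloxy)methyl]-2-[(R)-{3,5-dimethoxy-4-[(methylsulfonyl)oxy]phenyl}(hydroxy)methyl]-7-[(methylsulfonyl)oxy]-1,3-benzodioxole-5-carboxylate (ketal carbon unassigned) | COc1cc([C@@H](O)C2(COCc3ccccc3)Oc3cc(C(=O)OC)cc(OS(C)(=O)=O)c3O2)cc(OC)c1OS(C)(=O)=O
A6 | alternative 3 | methyl (2S,3S)-3-[(benzyloxy)methyl]-2-[4-(benzyloxy)-3,5-dimethoxyphenyl]-5-[(tert-butyldimethylsilyl)oxy]-2,3-dihydro-1,4-benzodioxine-7-carboxylate | COc1cc([C@@H]2Oc3cc(C(=O)OC)cc(O[Si](C)(C)C(C)(C)C)c3O[C@H]2COCc2ccccc2)cc(OC)c1OCc1ccccc1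
A7 | alternative 3 | methyl (2S)-3-[(benzyloxy)methyl]-2-[4-(benzyloxy)-3,5-dimethoxyphenyl]-4-[(tert-butyldimethylsilyl)oxy]-3-hydroperoxy-2,3-dihydro-1-benzofuran-6-carboxylate (C3 unassigned) | COc1cc([C@@H]2Oc3cc(C(=O)OC)cc(O[Si](C)(C)C(C)(C)C)c3C2(OO)COCc2ccccc2)cc(OC)c1OCc1ccccc1
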